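**Remark on the chemistry (assumption):** the two biaryl axes of the target carry too few ortho substituents to be configurationally fixed and the structure shows no axial descriptor, so the target is treated as achiral.

Compound numbers refer to the compound list after the steps. Positions are written as C2(A), C4(B) and so on: the locant of an 8-methoxynaphthalen-1-ol unit followed by the unit letter.

## Analysis of the target

The target 20 is a linear ternaphthalene made of three 8-methoxynaphthalen-1-ol units A, B and C, joined by the biaryl bonds C2(A)–C2(B) and C4(B)–C2(C). It has no stereocentre, so the whole problem is one of regiochemistry. Each unit carries a free naphthol hydrogen-bonded to a peri methoxy group. These electron-rich naphthols are easily oxidised to quinones or coupled oxidatively, so they should be set free late and without any oxidant. The synthesis is hard because three almost identical units must be joined through different positions (2 to 2 and 4 to 2). The central unit B is substituted both ortho and para to its oxygen, and direct oxidative or electrophilic coupling of the monomer 2 cannot tell these sites apart. In each peri pair one oxygen must also end as OH and the other as OMe. The strategy rests on the C2(A)=C3(A) bond: it joins the aryl-bearing C2(A) to C3(A)–H and lies next to the oxygen-bearing C1(A). The phenol ring of unit A is therefore the enol of a 2-aryl-4H-naphthalen-1-one whose alkene can be the product of a ring-closing metathesis, with C1(A) as the ketone carbon of the diene.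

## Retrosynthetic reasoning

**20 to 19.** The oxygens on C1(B) and C1(C) are masked as methoxymethyl ethers in 19. These acetals survive the organolithium, palladium and ruthenium steps, act as directing groups for lithiation, and come off with mild acid, which the oxidation-prone triol tolerates. The O1(A) hydroxyl needs no protection because it is created only in the penultimate step.

**19 to 17 (through 18).** The C2(A)=C3(A) bond is cut. This opens the phenol ring of unit A to the diene 17, a 2-aryl-prop-2-en-1-one whose ketone sits on a benzene ring between a methoxy group and an allyl arm. Cutting here keeps the A–B bond on the enone carbon, so no aromatic position of unit A has to be coupled, and the peri relation of O1(A) and the methoxy group follows from the substitution pattern of one benzene ring. In the forward direction a ruthenium carbene must join the enone methylene and the allyl terminus, and the resulting keto tautomer 18 must enolise to the naphthol 19.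

**17 to 15.** The exocyclic methylene carbon is removed, which leads to the deoxybenzoin 15. Its CH2 group is flanked by a ketone and an aryl ring, so a Mannich-type methylenation should install the carbon cleanly at that position and nowhere else.

**15 to 10 and 14.** The bond between the CH2 carbon and C2(B) is cut. The later, hindered A–B biaryl bond is thus made as an sp3–sp2 bond by palladium-catalysed arylation of the methyl ketone 14 with the aryl bromide 10. The two fragments are of comparable size, so the route is convergent at this point.

**14 to 12 and 13, and 12 to 11.** The aryl–allyl bond is cut. The phenol of the acetophenone 11 lies ortho to the acetyl group, exactly where the allyl arm is needed, and the methoxy group on the other side becomes the peri methoxy group of unit A. The phenol is activated as the triflate 12 and coupled with the allylboronate 13.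

**10 to 8 (through 9).** The C2(B)–Br bond is cut. In the dimer 8 the acetal on O1(B) is the only directing group with a free ortho C–H, because the ortho position of the acetal on unit C is taken by the biaryl bond. Directed lithiation to 9 followed by bromine transfer should therefore mark C2(B) alone.

**8 to 5 and 7.** The C4(B)–C2(C) bond is cut by a cross-coupling disconnection. It is the only biaryl bond of the route made between two aromatic rings, and the positions of boron in 5 and bromine in 7 fix its regiochemistry.

**5 to 3 to 2, 7 to 6 to 2, and 2 to 1.** Both coupling partners come from the monomer 2 by two complementary modes of regiocontrol. Ortho functionalisation uses directed lithiation of the acetal 3 (through 4). Para functionalisation uses electrophilic bromination of the free naphthol 2 to 6, followed by protection to 7. The monomer 2 comes from the symmetric diol 1 by a single O-methylation.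

## Alternatives that were turned down

**Alternative 1:** The central unit B is cut at C1(B)–C8a(B) and C4(B)–C4a(B). Its methoxy-bearing benzo ring then comes from the aryne A4, released by fluoride from the silyl aryl triflate A3. Carbons C1(B) to C4(B) and the oxygen come from the 2,4-dinaphthylfuran A2, which already carries units C and A. The forward key step is a [4+2] cycloaddition giving the oxygen-bridged adduct A1. Acid would then open the bridge at the aryl-bearing bridgehead and leave the hydroxyl on the hydrogen-bearing one.
- For it: the route is highly convergent, the central ring is made last, and the acid that opens the bridge could remove the acetals in the same operation. On convergence it is stronger than the chosen route.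
- Against it: both A4 and A2 are unsymmetrical, and neither sterics nor the polarisation of the aryne gives a dependable preference for placing the methoxy group next to the unsubstituted furan carbon. The other orientation leads to a constitutional isomer with the methoxy group on the wrong peri side, which would be hard to separate. A2 also needs its own synthesis with two hindered naphthyl–furan bonds.
- Comparison: the chosen strategy offers regiochemistry that is fixed by construction in every bond-forming step.

**Alternative 2:** Both outer phenol rings are cut at C1–C2 of units A and C. The precursor A6 is a B core with two 3-arylallyl arms, each aryl ring carrying a diethylamide between a methoxy group and the arm. A lithium amide base would deprotonate both doubly activated CH2 groups, each allyl anion would attack its neighbouring amide, and loss of the amine and enolisation would give A5.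
- For it: the anionic annulation of ortho-allyl benzamides to 1-naphthols is an established reaction type. Two rings would form in one operation, no transition metal is needed in the key step, and the two positions of the B core carry identical arms, so they need not be differentiated. In step count from the B core it is stronger than the chosen route.
- Against it: each amide is flanked on both sides and is a very shielded electrophile. The 1,3-diarylallyl anion is strongly stabilised and ambident. Only the Z arrangement about the C3–C4 bond can reach the carbonyl. The carbon that attacks becomes fully substituted next to the B core. Two such closures must both succeed on one molecule, one of them beside the peri-crowded C4(B).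
- Comparison: the chosen strategy closes one ring by a neutral, catalytic process with an irreversible aromatisation as its sink.

**Alternative 3:** Unit A is cut at C1(A)–C8a(A) and taken back to the tetralone level. Halogen–lithium exchange on the bromo Weinreb amide A8 with an alkyllithium would give an aryllithium that adds to the amide (Parham cyclisation) and forms the racemic tetralone A7. A7 would then be dehydrogenated to 19.
- For it: the position of the bromine fixes the regiochemistry, the chelated tetrahedral intermediate prevents over-addition, and the ring closure itself is at least as robust as a metathesis and has no alkene-migration problem.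
- Against it: A8 has an acidic C–H between the amide and the aryl group that can quench the aryllithium intramolecularly. Its assembly needs an extra alkylation with a separately made phenethyl electrophile. The final dehydrogenation calls for an oxidant or forcing conditions on a molecule with three very electron-rich naphthalenes.
- Comparison: the chosen strategy delivers the aromatic oxidation level directly by tautomerisation and needs no redox step.

Key step: step 12

## Route

Step 1
Reactants: 1 naphthalene-1,8-diol
Product: 2 8-methoxynaphthalen-1-ol
Conditions: MeI (1.1 equiv), K2CO3, acetone, reflux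
Reagents that add atoms: iodomethane, CI
Why: Williamson O-methylation; the mono-phenoxide is stabilised by the peri hydroxyl, and the remaining OH of 2 is hydrogen-bonded to the new methoxy group and far less acidic, so alkylation should stop after one methyl group.

Step 2
Reactants: 2 8-methoxynaphthalen-1-ol
Product: 3 1-methoxy-8-(methoxymethoxy)naphthalene
Conditions: NaH, DMF, 0 °C; MOMCl, 0 °C → rt
Reagents that add atoms: chloromethyl methyl ether, COCCl
Why: Irreversible deprotonation breaks the peri hydrogen bond and the naphthoxide is alkylated by the α-chloro ether (Williamson-type acetal formation); the MOM group protects the oxygen and later directs lithiation.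

Step 3
Reactants: 3 1-methoxy-8-(methoxymethoxy)naphthalene
Product: 5 2-[8-methoxy-1-(methoxymethoxy)naphthalen-2-yl]-4,4,5,5-tetramethyl-1,3,2-dioxaborolane, via aryllithium 4 (not isolated)
Conditions: n-BuLi, TMEDA, THF, −78 → 0 °C; then i-PrOBpin, −78 °C → rt; aqueous work-up
Reagents that add atoms: 2-isopropoxy-4,4,5,5-tetramethyl-1,3,2-dioxaborolane, CC(C)OB1OC(C)(C)C(C)(C)O1
Why: Directed ortho metalation; the chelating OMOM group is a stronger director than OMe and its peri position is blocked, so lithium should enter at C2, and the aryllithium is trapped as the pinacol boronate.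

Step 4
Reactants: 2 8-methoxynaphthalen-1-ol
Product: 6 4-bromo-8-methoxynaphthalen-1-ol
Conditions: NBS (1.0 equiv), MeCN, −20 → 0 °C
Reagents that add atoms: N-bromosuccinimide, O=C1CCC(=O)N1Br
Why: Electrophilic aromatic bromination; the free hydroxyl is the strongest activator, so the phenol ring should react, and in polar acetonitrile 1-naphthols are brominated mainly at the para position C4.

Step 5
Reactants: 6 4-bromo-8-methoxynaphthalen-1-ol
Product: 7 1-bromo-5-methoxy-4-(methoxymethoxy)naphthalene
Conditions: NaH, DMF, 0 °C; MOMCl, 0 °C → rt
Reagents that add atoms: chloromethyl methyl ether, COCCl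
Why: Williamson-type acetal formation as in step 2; the aryl bromide is inert to these conditions.

Step 6
Reactants: 7 1-bromo-5-methoxy-4-(methoxymethoxy)naphthalene; 5 2-[8-methoxy-1-(methoxymethoxy)naphthalen-2-yl]-4,4,5,5-tetramethyl-1,3,2-dioxaborolane
Product: 8 5,8'-dimethoxy-4,1'-bis(methoxymethoxy)-1,2'-binaphthalene
Conditions: Pd(OAc)2 (cat.), SPhos (2-dicyclohexylphosphino-2',6'-dimethoxybiphenyl, cat.), K3PO4, toluene/H2O, 90 °C
Reagents that add atoms: none
Why: Suzuki–Miyaura coupling; a dialkylbiarylphosphine ligand copes with the ortho-alkoxy boronate and the peri-flanked naphthyl bromide, and the positions of boron and bromine fix the C4(B)–C2(C) bond.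

Step 7
Reactants: 8 5,8'-dimethoxy-4,1'-bis(methoxymethoxy)-1,2'-binaphthalene
Product: 10 3-bromo-5,8'-dimethoxy-4,1'-bis(methoxymethoxy)-1,2'-binaphthalene, via binaphthyllithium 9 (not isolated)
Conditions: n-BuLi, TMEDA, THF, −78 → 0 °C; then BrCl2C–CCl2Br, −78 °C → rt
Reagents that add atoms: 1,2-dibromo-1,1,2,2-tetrachloroethane, BrC(Cl)(Cl)C(Cl)(Cl)Br
Why: Directed ortho metalation followed by bromine transfer; only the OMOM group of unit B has a free ortho C–H, at C2(B), since the ortho position of the OMOM group of unit C is occupied by the biaryl bond, and methoxy groups are weaker directors.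

Step 8
Reactants: 11 1-(2-hydroxy-6-methoxyphenyl)ethanone
Product: 12 2-acetyl-3-methoxyphenyl trifluoromethanesulfonate
Conditions: Tf2O, pyridine, CH2Cl2, 0 °C → rt
Reagents that add atoms: trifluoromethanesulfonic anhydride, O=S(=O)(OS(=O)(=O)C(F)(F)F)C(F)(F)F
Why: O-Sulfonylation of the phenol; this turns the hydroxyl ortho to the acetyl group into a cross-coupling handle at the position where the allyl arm is needed.

Step 9
Reactants: 12 2-acetyl-3-methoxyphenyl trifluoromethanesulfonate; 13 allylboronic acid pinacol ester
Product: 14 1-[2-methoxy-6-(prop-2-en-1-yl)phenyl]ethanone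
Conditions: Pd(PPh3)4 (cat.), CsF, THF, reflux
Reagents that add atoms: none
Why: Suzuki–Miyaura allylation of an aryl triflate activated by its ortho acetyl group; fluoride activates the boronate under nearly neutral conditions, which limits migration of the allyl double bond into conjugation.

Step 10
Reactants: 14 1-[2-methoxy-6-(prop-2-en-1-yl)phenyl]ethanone; 10 3-bromo-5,8'-dimethoxy-4,1'-bis(methoxymethoxy)-1,2'-binaphthalene
Product: 15 2-[5,8'-dimethoxy-4,1'-bis(methoxymethoxy)-1,2'-binaphthalen-3-yl]-1-[2-methoxy-6-(prop-2-en-1-yl)phenyl]ethanone
Conditions: Pd2(dba)3 (cat.), P(t-Bu)3 (cat.), NaOt-Bu (2.2 equiv), THF, 50 °C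
Reagents that add atoms: none
Why: Palladium-catalysed ketone α-arylation (enolate cross-coupling of the Buchwald–Hartwig type); the methyl ketone has a single enolisable site, the bulky electron-rich phosphine allows a mild temperature, and the product rests as its stabilised enolate, whose second arylation is blocked by the ortho-substituted aryl group.

Step 11
Reactants: 15 2-[5,8'-dimethoxy-4,1'-bis(methoxymethoxy)-1,2'-binaphthalen-3-yl]-1-[2-methoxy-6-(prop-2-en-1-yl)phenyl]ethanone
Product: 17 2-[5,8'-dimethoxy-4,1'-bis(methoxymethoxy)-1,2'-binaphthalen-3-yl]-1-[2-methoxy-6-(prop-2-en-1-yl)phenyl]prop-2-en-1-one, via Mannich base 16 (not isolated)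
Conditions: Me2NCH2NMe2, Ac2O, DMF, rt → 60 °C
Reagents that add atoms: N,N,N',N'-tetramethylmethanediamine, CN(C)CN(C)C
Why: Mannich methylenation; acetic anhydride converts the aminal into the N,N-dimethylmethaniminium ion, the enol of the doubly activated CH2 group attacks it, and N-acylation of the Mannich base triggers β-elimination to the 1,1-disubstituted enone, which is used without storage.

Step 12
Reactants: 17 2-[5,8'-dimethoxy-4,1'-bis(methoxymethoxy)-1,2'-binaphthalen-3-yl]-1-[2-methoxy-6-(prop-2-en-1-yl)phenyl]prop-2-en-1-one
Product: 19 8,8',8''-trimethoxy-1',1''-bis(methoxymethoxy)-2,2':4',2''-ternaphthalen-1-ol, via keto tautomer 18 (not isolated)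
Conditions: second-generation Grubbs catalyst (H2IMes)(PCy3)Cl2Ru=CHPh (5–10 mol %), degassed toluene (high dilution), 80 °C, argon sparge
Reagents that add atoms: none
Why: The ruthenium benzylidene first exchanges with the accessible, electron-neutral allyl alkene; the new alkylidene then adds across the tethered enone C=CH2 in a [2+2] step, and cycloreversion of the ruthenacyclobutane forms C2(A)=C3(A) and a ruthenium methylidene that carries the chain and expels ethene. The closest known reaction type is the ring-closing metathesis of 1-(2-allylaryl)prop-2-en-1-ones to 1-naphthols by metathesis and tautomerisation. The ring closed is the six-membered carbocycle C1–C4, C4a, C8a of unit A, formed by metathesis between two tethered terminal alkenes with the new trisubstituted alkene endocyclic and conjugated to the ketone. The primary product 18 has a C4 methylene activated by the arene and the enone, and it should enolise to the naphthol 19, gaining aromaticity and an O–H···OMe hydrogen bond, which makes the sequence irreversible. No stereocentre is formed. The step needs ring closure to be faster than ruthenium hydride-mediated migration of the allyl double bond (which would lead to a five-membered closure) and faster than intermolecular coupling of allyl termini. The ortho arrangement of ketone and allyl arm on one benzene ring holds the two alkenes close, and high dilution, removal of ethene and fresh catalyst favour the intramolecular path, while the hindered electron-poor enone is a poor partner for any intermolecular metathesis. The methyl ethers, the MOM acetals and the new naphthol are spectators.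

Step 13
Reactants: 19 8,8',8''-trimethoxy-1',1''-bis(methoxymethoxy)-2,2':4',2''-ternaphthalen-1-ol
Product: 20 8,8',8''-trimethoxy-2,2':4',2''-ternaphthalene-1,1',1''-triol
Conditions: HCl (3 M aq.), MeOH/THF, 45 °C, under argon
Reagents that add atoms: none
Why: Acid-catalysed acetal cleavage; methanol traps the methoxymethyl cation so that it does not alkylate the electron-rich rings, the methyl ethers are stable to these conditions, and exclusion of air protects the triol from oxidation.

## Compound list

1 | naphthalene-1,8-diol | Oc1cccc2cccc(O)c12 | starting material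
2 | 8-methoxynaphthalen-1-ol | COc1cccc2cccc(O)c12 | intermediate
3 | 1-methoxy-8-(methoxymethoxy)naphthalene | COCOc1cccc2cccc(OC)c12 | intermediate
4 | [8-methoxy-1-(methoxymethoxy)naphthalen-2-yl]lithium | [Li]c1ccc2cccc(OC)c2c1OCOC | intermediate
5 | 2-[8-methoxy-1-(methoxymethoxy)naphthalen-2-yl]-4,4,5,5-tetramethyl-1,3,2-dioxaborolane | COCOc1c(B2OC(C)(C)C(C)(C)O2)ccc2cccc(OC)c12 | intermediate
6 | 4-bromo-8-methoxynaphthalen-1-ol | COc1cccc2c(Br)ccc(O)c12 | intermediate
7 | 1-bromo-5-methoxy-4-(methoxymethoxy)naphthalene | COCOc1ccc(Br)c2cccc(OC)c12 | intermediate
8 | 5,8'-dimethoxy-4,1'-bis(methoxymethoxy)-1,2'-binaphthalene | COCOc1ccc(-c2ccc3cccc(OC)c3c2OCOC)c2cccc(OC)c12 | intermediate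
9 | [5,8'-dimethoxy-4,1'-bis(methoxymethoxy)-1,2'-binaphthalen-3-yl]lithium | [Li]c1cc(-c2ccc3cccc(OC)c3c2OCOC)c2cccc(OC)c2c1OCOC | intermediate
10 | 3-bromo-5,8'-dimethoxy-4,1'-bis(methoxymethoxy)-1,2'-binaphthalene | Brc1cc(-c2ccc3cccc(OC)c3c2OCOC)c2cccc(OC)c2c1OCOC | intermediate
11 | 1-(2-hydroxy-6-methoxyphenyl)ethanone | COc1cccc(O)c1C(C)=O | starting material
12 | 2-acetyl-3-methoxyphenyl trifluoromethanesulfonate | COc1cccc(OS(=O)(=O)C(F)(F)F)c1C(C)=O | intermediate
13 | allylboronic acid pinacol ester (4,4,5,5-tetramethyl-2-(prop-2-en-1-yl)-1,3,2-dioxaborolane) | C=CCB1OC(C)(C)C(C)(C)O1 | starting material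
14 | 1-[2-methoxy-6-(prop-2-en-1-yl)phenyl]ethanone | C=CCc1cccc(OC)c1C(C)=O | intermediate
15 | 2-[5,8'-dimethoxy-4,1'-bis(methoxymethoxy)-1,2'-binaphthalen-3-yl]-1-[2-methoxy-6-(prop-2-en-1-yl)phenyl]ethanone | C=CCc1cccc(OC)c1C(=O)Cc1cc(-c2ccc3cccc(OC)c3c2OCOC)c2cccc(OC)c2c1OCOC | intermediate
16 | racemic 2-[5,8'-dimethoxy-4,1'-bis(methoxymethoxy)-1,2'-binaphthalen-3-yl]-3-(dimethylamino)-1-[2-methoxy-6-(prop-2-en-1-yl)phenyl]propan-1-one | C=CCc1cccc(OC)c1C(=O)C(CN(C)C)c1cc(-c2ccc3cccc(OC)c3c2OCOC)c2cccc(OC)c2c1OCOC | intermediate
17 | 2-[5,8'-dimethoxy-4,1'-bis(methoxymethoxy)-1,2'-binaphthalen-3-yl]-1-[2-methoxy-6-(prop-2-en-1-yl)phenyl]prop-2-en-1-one | C=CCc1cccc(OC)c1C(=O)C(=C)c1cc(-c2ccc3cccc(OC)c3c2OCOC)c2cccc(OC)c2c1OCOC | intermediate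
18 | 2-[5,8'-dimethoxy-4,1'-bis(methoxymethoxy)-1,2'-binaphthalen-3-yl]-8-methoxynaphthalen-1(4H)-one | COc1cccc2CC=C(c3cc(-c4ccc5cccc(OC)c5c4OCOC)c4cccc(OC)c4c3OCOC)C(=O)c12 | intermediate
19 | 8,8',8''-trimethoxy-1',1''-bis(methoxymethoxy)-2,2':4',2''-ternaphthalen-1-ol | COc1cccc2ccc(-c3cc(-c4ccc5cccc(OC)c5c4OCOC)c4cccc(OC)c4c3OCOC)c(O)c12 | intermediate
20 | 8,8',8''-trimethoxy-2,2':4',2''-ternaphthalene-1,1',1''-triol | COc1cccc2ccc(-c3cc(-c4ccc5cccc(OC)c5c4O)c4cccc(OC)c4c3O)c(O)c12 | target

## Step count and risk

Total step count: 13. Longest linear sequence: 9 steps (steps 1, 4, 5, 6, 7, 10, 11, 12, 13).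

**Step 12 (key step).**
- What may go wrong: migration of the allyl double bond into conjugation under ruthenium hydride catalysis before ring closure, followed by closure of a five-membered ring; or failure of the hindered, electron-poor 1,1-disubstituted enone to engage, so that only intermolecular coupling of allyl termini takes place. The cause would be the very bulky α-aryl group beside the reacting alkene.
- Fallback: it sets out from 15 and avoids the enone altogether. Oxidative cleavage of the allyl alkene (OsO4 cat., NaIO4, 2,6-lutidine, dioxane/H2O, rt; Lemieux–Johnson) should give {2-[(5,8'-dimethoxy-4,1'-bis(methoxymethoxy)-1,2'-binaphthalen-3-yl)acetyl]-3-methoxyphenyl}acetaldehyde F1. Mild base (K2CO3, MeOH, rt) should then bring about an intramolecular aldol condensation of the deoxybenzoin CH2 group onto the aldehyde. Dehydration gives 18, which enolises, and the route is rejoined at 19.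

**Step 10.**
- What may go wrong: migration of the allyl double bond under the alkoxide base, consumption of the alkene by the arylpalladium intermediate in a Heck-type process, or slow enolate arylation because the 2,6-disubstituted aryl ketone is twisted and both partners are hindered.
- Fallback: the arylation is carried out before the allyl group exists; it sets out from 11 and 10. Benzylation of 11 (BnBr, K2CO3, DMF) gives 1-[2-(benzyloxy)-6-methoxyphenyl]ethanone F2. α-Arylation of F2 with 10 under the conditions of step 10 gives 1-[2-(benzyloxy)-6-methoxyphenyl]-2-[5,8'-dimethoxy-4,1'-bis(methoxymethoxy)-1,2'-binaphthalen-3-yl]ethanone F3. Hydrogenolysis (H2, Pd/C, EtOAc) gives 2-[5,8'-dimethoxy-4,1'-bis(methoxymethoxy)-1,2'-binaphthalen-3-yl]-1-(2-hydroxy-6-methoxyphenyl)ethanone F4. Triflation of the phenol (PhNTf2, K2CO3, THF) gives 2-[(5,8'-dimethoxy-4,1'-bis(methoxymethoxy)-1,2'-binaphthalen-3-yl)acetyl]-3-methoxyphenyl trifluoromethanesulfonate F5. Allylation of F5 with 13 (Pd(PPh3)4, CsF, THF) rejoins the route at 15. Steps 8 and 9 are then not needed.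

**Step 4.**
- What may go wrong: bromination ortho instead of para to the hydroxyl, attack on the methoxy-bearing ring, or double bromination, since the hydroxyl and methoxy groups activate four positions.
- Fallback: it sets out from 2 and replaces selectivity in the bromination by selectivity in a halogen–lithium exchange. Exhaustive bromination of the phenol ring (NBS, 2 equiv, MeCN) gives 2,4-dibromo-8-methoxynaphthalen-1-ol F6. Protection (NaH, MOMCl, DMF) gives 2,4-dibromo-8-methoxy-1-(methoxymethoxy)naphthalene F7. Exchange with n-BuLi (1 equiv, THF, −78 °C) should occur at the bromine ortho to the chelating OMOM group, and protonation with MeOH rejoins the route at 7.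

**Step 7.**
- What may go wrong: incomplete metalation because the OMOM group is crowded between the peri methoxy group and the biaryl-bearing ring, or lithiation ortho to a methoxy group.
- Fallback: it sets out from 2 and places both halogens by electrophilic substitution before the coupling. Para iodination (NIS, MeCN, 0 °C) gives 4-iodo-8-methoxynaphthalen-1-ol F8. Ortho bromination at the only remaining position of the phenol ring (NBS, cat. i-Pr2NH, CH2Cl2) gives 2-bromo-4-iodo-8-methoxynaphthalen-1-ol F9. Protection (NaH, MOMCl, DMF) gives 2-bromo-4-iodo-8-methoxy-1-(methoxymethoxy)naphthalene F10. A Suzuki–Miyaura coupling with 5 at the more reactive and less hindered C–I bond (Pd(PPh3)4, Na2CO3, DME/H2O, 60 °C) rejoins the route at 10. Steps 4 to 7 are then not needed.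

## Further compounds

F1 | step 12 | {2-[(5,8'-dimethoxy-4,1'-bis(methoxymethoxy)-1,2'-binaphthalen-3-yl)acetyl]-3-methoxyphenyl}acetaldehyde | O=CCc1cccc(OC)c1C(=O)Cc1cc(-c2ccc3cccc(OC)c3c2OCOC)c2cccc(OC)c2c1OCOC
F2 | step 10 | 1-[2-(benzyloxy)-6-methoxyphenyl]ethanone | COc1cccc(OCc2ccccc2)c1C(C)=O
F3 | step 10 | 1-[2-(benzyloxy)-6-methoxyphenyl]-2-[5,8'-dimethoxy-4,1'-bis(methoxymethoxy)-1,2'-binaphthalen-3-yl]ethanone | COc1cccc(OCc2ccccc2)c1C(=O)Cc1cc(-c2ccc3cccc(OC)c3c2OCOC)c2cccc(OC)c2c1OCOC
F4 | step 10 | 2-[5,8'-dimethoxy-4,1'-bis(methoxymethoxy)-1,2'-binaphthalen-3-yl]-1-(2-hydroxy-6-methoxyphenyl)ethanone | COc1cccc(O)c1C(=O)Cc1cc(-c2ccc3cccc(OC)c3c2OCOC)c2cccc(OC)c2c1OCOC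
F5 | step 10 | 2-[(5,8'-dimethoxy-4,1'-bis(methoxymethoxy)-1,2'-binaphthalen-3-yl)acetyl]-3-methoxyphenyl trifluoromethanesulfonate | COc1cccc(OS(=O)(=O)C(F)(F)F)c1C(=O)Cc1cc(-c2ccc3cccc(OC)c3c2OCOC)c2cccc(OC)c2c1OCOC
F6 | step 4 | 2,4-dibromo-8-methoxynaphthalen-1-ol | COc1cccc2c(Br)cc(Br)c(O)c12
F7 | step 4 | 2,4-dibromo-8-methoxy-1-(methoxymethoxy)naphthalene | COCOc1c(Br)cc(Br)c2cccc(OC)c12
F8 | step 7 | 4-iodo-8-methoxynaphthalen-1-ol | COc1cccc2c(I)ccc(O)c12
F9 | step 7 | 2-bromo-4-iodo-8-methoxynaphthalen-1-ol | COc1cccc2c(I)cc(Br)c(O)c12
F10 | step 7 | 2-bromo-4-iodo-8-methoxy-1-(methoxymethoxy)naphthalene | COCOc1c(Br)cc(I)c2cccc(OC)c12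
A1 | alternative 1 | racemic 8-methoxy-2,4-bis[8-methoxy-1-(methoxymethoxy)naphthalen-2-yl]-1,4-dihydro-1,4-epoxynaphthalene (one enantiomer drawn) | COCOc1c(ccc2cccc(OC)c12)[C@@]34C=C(c5ccc6cccc(OC)c6c5OCOC)[C@@H](O3)c3c(OC)cccc34
A2 | alternative 1 | 2,4-bis[8-methoxy-1-(methoxymethoxy)naphthalen-2-yl]furan | o1cc(-c2ccc3cccc(OC)c3c2OCOC)cc1-c1ccc2cccc(OC)c2c1OCOC
A3 | alternative 1 | 3-methoxy-2-(trimethylsilyl)phenyl trifluoromethanesulfonate | COc1cccc(OS(=O)(=O)C(F)(F)F)c1[Si](C)(C)C
A4 | alternative 1 | 3-methoxybenzyne (3-methoxy-1,2-didehydrobenzene) | COC1=CC=CC#C1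
A5 | alternative 2 | 8,8',8''-trimethoxy-1'-(methoxymethoxy)-2,2':4',2''-ternaphthalene-1,1''-diol | COc1cccc2ccc(-c3cc(-c4ccc5cccc(OC)c5c4O)c4cccc(OC)c4c3OCOC)c(O)c12
A6 | alternative 2 | 2,2'-{[8-methoxy-1-(methoxymethoxy)naphthalene-2,4-diyl]bis[(1E)-prop-1-ene-3,1-diyl]}bis(N,N-diethyl-6-methoxybenzamide) | COCOc1c(C/C=C/c2cccc(OC)c2C(=O)N(CC)CC)cc(C/C=C/c2cccc(OC)c2C(=O)N(CC)CC)c2cccc(OC)c12
A7 | alternative 3 | racemic 2-[5,8'-dimethoxy-4,1'-bis(methoxymethoxy)-1,2'-binaphthalen-3-yl]-8-methoxy-3,4-dihydronaphthalen-1(2H)-one | COc1cccc2CCC(c3cc(-c4ccc5cccc(OC)c5c4OCOC)c4cccc(OC)c4c3OCOC)C(=O)c12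
A8 | alternative 3 | racemic 4-(2-bromo-3-methoxyphenyl)-2-[5,8'-dimethoxy-4,1'-bis(methoxymethoxy)-1,2'-binaphthalen-3-yl]-N-methoxy-N-methylbutanamide | COc1cccc(CCC(C(=O)N(C)OC)c2cc(-c3ccc4cccc(OC)c4c3OCOC)c3cccc(OC)c3c2OCOC)c1Br
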